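The vessel I watched was closed, stirred and held at 35 °C, and I wanted to know what it would hold at 2.5 d and which remedy would then pay.

| flask | starting material | reagent | initiator | temperature | remark | time |
|---|---|---|---|---|---|---|
| teal | 0.50 M | 0.40 M | 65 mM | 35 °C | the very flask that is asked about, followed so far |  |
| red | 0.50 M | 0.40 M | 130 mM | 35 °C | run made earlier |  |
| flask | 0.50 M | 0.400 M | 65 mM | 35 °C |  | 2.5 d |

| run | time / h | target / % |
|---|---|---|
| teal | 3.00 | 33.1 |
| teal | 10.0 | 68.0 |
| teal | 15.0 | 75.8 |
| teal | 25.0 | 79.6 |
| teal | 40.0 | 79.0 |
| teal | 50.0 | 80.4 |
| red | 0.200 | 4.2 |
| red | 0.333 | 6.3 |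
| red | 0.500 | 9.4 |
| red | 0.833 | 14.9 |
| red | 1.33 | 24.3 |
| red | 2.50 | 38.2 |

(scatter of a reading: 0.5 percentage points)

- autumn: at 2.5 d take out 90% of the target then present, then wait 2.5 d
- summer: change nothing and wait 2.5 d more
- noon: at 2.5 d raise the temperature by 10 K, then wait 2.5 d
- dawn: at 2.5 d add reagent, 100% of the amount charged, then wait 2.5 d

- removed target is counted in
- additions bring no volume worth counting
- the earlier runs do not show what temperature does; that part of a forecast is a guess

- target, in percent of the starting material first charged, at 2.5 d
- the remedy with the largest gain of target, or "none" below 2 percentage points (autumn / summer / noon / dawn / none)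
- target present, with what was taken out counted in, in percent of the starting material first charged, after autumn
- target present, with what was taken out counted in, in percent of the starting material first charged, after dawn

I counted turnovers. If each turnover takes one reagent and one starting material and leaves one target, the short charge, the limiting reagent, pays for a fixed number of them. The bench rule is that a plateau stands where that charge allows. I called the share of starting material that the reagent charge can turn into target the ceiling:

ceiling = c(reagent) / c(starting material) = 0.400 M / 0.50 M = 80.0%

The teal run, which is this very flask, read 79.6%, 79.0% and 80.4% over its last three readings, around the ceiling at a scatter of 0.5 percentage points. So I committed to the ceiling for the flask at 2.5 d, a little past the last reading at 50.0 h. Autumn, summer and noon bring no reagent, so the ceiling stayed where it was for them, although what heat does in noon was a guess.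

The rule has a border, where the ratio passes one and the other charge becomes the short one. Dawn crosses it:

ratio after dawn = 160%, above one, so ceiling = 100%

The forecast gave 80% for now, dawn as the best remedy, 80% after autumn and 99% after dawn, on the ground that “the plateau is most likely reagent exhaustion rather than a stall or an equilibrium”. My ceiling after dawn was a limit, and it stood above the forecast's figure.

The flask gave 80.0% at 2.5 d, level with the ceiling of 80.0%, with 0% of the reagent and 18.2% of the starting material free at 60.0 h. The best remedy was dawn, which gained 18 points against 0 points for each of the others, and autumn gave 80.0%. Dawn gave 98.2%, which is 1.8 points under its ceiling of 100%.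

    initiator → 2 initiating radical (k = 0.00120 h⁻¹, Ea = 102 kJ mol⁻¹)
    starting material + initiating radical → capped initiator + first chain carrier (k = 48000 M⁻¹ s⁻¹, Ea = 32.0 kJ mol⁻¹)
    2 first chain carrier → ended chains B (k = 7.60 × 10⁷ M⁻¹ s⁻¹, Ea = 9.00 kJ mol⁻¹)
    starting material + second chain carrier → released group + first chain carrier (k = 19000 M⁻¹ s⁻¹, Ea = 16.0 kJ mol⁻¹)
    reagent + first chain carrier → target + second chain carrier (k = 1.20 × 10⁷ M⁻¹ h⁻¹, Ea = 43.0 kJ mol⁻¹)
    2 second chain carrier → ended chains A (k = 9.00 × 10⁸ M⁻¹ s⁻¹, Ea = 10.0 kJ mol⁻¹)
    (constants at 35 °C)

With 1.2 M of starting material and the same reagent, the neighbour flask has a ceiling of 33.3%. Computed, that neighbour gave 33.3% at the same time, with 0% of its reagent free.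

(Readings and results stem from a simulated flask with made-up constants; scatter was added.)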